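**Retrosynthetic overview**
- The target is 2,4-dihydroxy-5-methyl-6-(13-methyltetradecyl)benzoic acid. The last step unmasks the carboxyl and the 2-OH from an isopropylidene acetal (a 1,3-benzodioxin-4-one).
- Key disconnection: the benzylic CH2–CH2 bond of the side chain. It is made by alkylating the terminal carbanion of a diketo-dioxinone trianion (a masked, open-chain tetraketide) with 1-iodo-12-methyltridecane. The same operation then folds the chain into the benzene ring by an aldol closure between the future ring carbons C1 and C6, followed by dehydration.
- Enabling feature: the benzene ring carries the carboxyl at C1 and oxygen at C2 and C4, an alternating polyketide pattern. The ring can therefore be unfolded into a poly-β-carbonyl chain in which ring carbon C6 is a ketone carbon, the benzylic CH2 is its terminal α-methyl, and the C5 methyl sits on the carbon between the C4 and C6 carbonyls.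
- The diketo-dioxinone comes from 2,2,6-trimethyl-4H-1,3-dioxin-4-one by two C-acylations. The iodide comes from 10-bromodecan-1-ol and isobutylmagnesium bromide (Cu catalysis), then iodination.
- Ring order: the 1,3-dioxin-4-one ring is bought; the benzene ring is the only ring formed, in the key step.

Key step: step 5

Remark on the chemistry: the target has no stereocentre and no other stereogenic element. It is achiral, so the route needs no stereocontrol and gives the single compound drawn.

**Step 1**
Reactants: 1 10-bromodecan-1-ol; 2 isobutylmagnesium bromide
Product: 3 12-methyltridecan-1-ol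
Conditions: 2 (2.5 equiv), Li2CuCl4 (3 mol%), THF, −20 °C → rt; aq NH4Cl
Reagents that add atoms: none
Why: Kochi–Schlosser Cu-catalysed sp3–sp3 coupling: one equivalent of Grignard reagent turns the OH into an inert magnesium alkoxide, and the cuprate formed in situ should displace the primary bromide without β-elimination.

**Step 2**
Reactants: 3 12-methyltridecan-1-ol
Product: 4 1-iodo-12-methyltridecane
Conditions: I2, PPh3, imidazole, CH2Cl2, 0 °C → rt
Reagents that add atoms: iodine, II
Why: Appel-type (Garegg–Samuelsson) iodination: the alkoxyphosphonium iodide of the primary alcohol should collapse by SN2 to the primary iodide, driven by formation of Ph3P=O.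

**Step 3**
Reactants: 5 2,2,6-trimethyl-4H-1,3-dioxin-4-one (2.0 equiv); 6 propionyl chloride (1.0 equiv)
Product: 7 2,2-dimethyl-6-(2-oxobutyl)-4H-1,3-dioxin-4-one
Conditions: LiHMDS (2.1 equiv), THF, −78 °C; then 6, −78 → −40 °C; cold 1 M HCl
Reagents that add atoms: none
Why: Vinylogous Claisen C-acylation: the lithium dienolate of the diketene–acetone adduct reacts with acyl chlorides at the 6-methyl (γ) carbon, and the second equivalent of dienolate takes up the more acidic proton of the product, so double acylation should not occur.

**Step 4**
Reactants: 7 2,2-dimethyl-6-(2-oxobutyl)-4H-1,3-dioxin-4-one; 8 N-methoxy-N-methylacetamide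
Product: 9 2,2-dimethyl-6-(3-methyl-2,4-dioxopentyl)-4H-1,3-dioxin-4-one
Conditions: LDA (2.3 equiv), THF, −78 °C; then 8 (1.2 equiv), −78 → −30 °C; cold 1 M HCl; short silica plug, used at once
Reagents that add atoms: none
Why: Crossed Claisen acylation of a Weiler-type dianion: the second deprotonation takes place at the α′-CH2 of the ethyl ketone, this more reactive carbanion attacks the Weinreb amide, and the chelated tetrahedral adduct should keep the 1,3-diketone masked until the acidic quench.

**Step 5**
Reactants: 9 2,2-dimethyl-6-(3-methyl-2,4-dioxopentyl)-4H-1,3-dioxin-4-one (1.15 equiv); 4 1-iodo-12-methyltridecane (1.0 equiv)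
Product: 11 7-hydroxy-2,2,6-trimethyl-5-(13-methyltetradecyl)-4H-1,3-benzodioxin-4-one, via chain-extended diketo-dioxinone 10 (not isolated)
Conditions: LDA (3.4 equiv), THF, −78 → −20 °C; then 4, DMPU, −78 → −10 °C; AcOH (4 equiv), −78 °C; then Et3N, CH2Cl2, rt; 1 M HCl work-up
Reagents that add atoms: none
Why: LDA removes the two doubly activated protons (side-chain C1′-H and C3′-H) and then a proton of the only remaining α-position, the terminal C5′ methyl; the trianion should react at this last-formed, least stabilised carbanion with primary iodide 4 in an SN2 step that forges the CH2–CH2 bond (Hauser–Harris terminal alkylation of a poly-β-carbonyl polyanion). Neutralisation gives 10, and Et3N then triggers intramolecular aldol addition of dioxinone C5 to the C4′ ketone, followed by dehydration and enolisation of the C2′ ketone, which is the known biomimetic aromatisation of diketo-dioxinones to isopropylidene-protected resorcylates. The benzene ring is closed in a 6-(enolexo)-exo-trig aldol mode between the future ring carbons C1 and C6, and aromatisation makes the closure irreversible. No stereocentre is formed, and the C3′ centre of 9 and 10 is lost on aromatisation. The step needs site selectivity among three carbanion centres, which the order of deprotonation should secure because the two internal sites are tied up as delocalised enolates and C3′ is fully substituted. It also needs a single folding mode, which the dioxinone ring should secure: it ties the carboxyl carbon and the C2 oxygen into a vinylogous ester acetal that cannot act as a Claisen acceptor or close a pyranone, so only the C5→C4′ aldol gives a six-membered ring.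

**Step 6**
Reactants: 11 7-hydroxy-2,2,6-trimethyl-5-(13-methyltetradecyl)-4H-1,3-benzodioxin-4-one
Product: 12 2,4-dihydroxy-5-methyl-6-(13-methyltetradecyl)benzoic acid
Conditions: KOH (aq, 10 equiv), DMSO, 60 °C; then 1 M HCl, 0 °C, pH 2, EtOAc extraction
Reagents that add atoms: potassium hydroxide, [K+].[OH-]
Why: Saponification of the aryl-ester-type lactone of the benzodioxinone: hydroxide adds to C4, the hemiketal left on the phenol oxygen loses acetone, and the resorcylate stays as its stable carboxylate until cold acidification, which should avoid decarboxylation.

**Compound list**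
1 | 10-bromodecan-1-ol | OCCCCCCCCCCBr | starting material
2 | isobutylmagnesium bromide | CC(C)C[Mg]Br | starting material
3 | 12-methyltridecan-1-ol | CC(C)CCCCCCCCCCCO | intermediate
4 | 1-iodo-12-methyltridecane | CC(C)CCCCCCCCCCCI | intermediate
5 | 2,2,6-trimethyl-4H-1,3-dioxin-4-one | CC1=CC(=O)OC(C)(C)O1 | starting material
6 | propionyl chloride | CCC(Cl)=O | starting material
7 | 2,2-dimethyl-6-(2-oxobutyl)-4H-1,3-dioxin-4-one | CCC(=O)CC1=CC(=O)OC(C)(C)O1 | intermediate
8 | N-methoxy-N-methylacetamide | CC(=O)N(C)OC | starting material
9 | 2,2-dimethyl-6-(3-methyl-2,4-dioxopentyl)-4H-1,3-dioxin-4-one (keto/enol mixture) | CC(=O)C(C)C(=O)CC1=CC(=O)OC(C)(C)O1 | intermediate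
10 | 2,2-dimethyl-6-(3,17-dimethyl-2,4-dioxooctadecyl)-4H-1,3-dioxin-4-one (not isolated) | CC(C)CCCCCCCCCCCCC(=O)C(C)C(=O)CC1=CC(=O)OC(C)(C)O1 | intermediate
11 | 7-hydroxy-2,2,6-trimethyl-5-(13-methyltetradecyl)-4H-1,3-benzodioxin-4-one | CC(C)CCCCCCCCCCCCc1c(C)c(O)cc2OC(C)(C)OC(=O)c12 | intermediate
12 | 2,4-dihydroxy-5-methyl-6-(13-methyltetradecyl)benzoic acid | Cc1c(O)cc(O)c(C(=O)O)c1CCCCCCCCCCCCC(C)C | target

**Totals**
Total step count: 6. Longest linear sequence: 4 steps (steps 3, 4, 5, 6; the branch through steps 1, 2, 5, 6 is equally long).

**Steps most likely to fail**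

Step 5. The third deprotonation may stay incomplete, alkylation may take place at an internal carbon or on oxygen, a second alkylation may follow proton transfer, or the chain may fold in a mode other than the aldol one. The fallback separates ring formation from chain attachment and sets out from 9. Compound 9 alone is aromatised (Et3N, CH2Cl2, then dilute HCl) to 7-hydroxy-2,2,5,6-tetramethyl-4H-1,3-benzodioxin-4-one F1. The phenol is protected (MOMCl, iPr2NEt, CH2Cl2) to give 7-(methoxymethoxy)-2,2,5,6-tetramethyl-4H-1,3-benzodioxin-4-one F2. Lateral lithiation with LDA (THF, −78 °C) should take place only at the C5 methyl, which is ortho to the lactone carbonyl and gives an extended enolate, while the C6 methyl is not conjugated. Alkylation of this anion with iodide 4 forms the same CH2–CH2 bond and gives 7-(methoxymethoxy)-2,2,6-trimethyl-5-(13-methyltetradecyl)-4H-1,3-benzodioxin-4-one F3. Removal of the MOM group (HCl, MeOH, rt) brings the route back at 11.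

Step 4. C-acylation of the hindered secondary carbanion by the Weinreb amide may be slow, so that proton transfer or O-acylation competes, and 9 may cyclise before it is used. The fallback sets out from 7 and replaces the acylation by an aldol addition and an oxidation. The dianion of 7 (LDA, THF, −78 °C) is added to acetaldehyde, a far more reactive electrophile, to give 6-(4-hydroxy-3-methyl-2-oxopentyl)-2,2-dimethyl-4H-1,3-dioxin-4-one F4 as a mixture of diastereomers, which does not matter because both centres are lost. Oxidation with Dess–Martin periodinane (CH2Cl2, rt) returns to the route at 9.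

Step 6. Saponification may be sluggish because the 7-phenoxide, para to the carbonyl-bearing carbon, deactivates the lactone, and the free resorcylic acid may lose CO2 during acidification. The fallback sets out from 11 and avoids both hot aqueous base and acid. Ring opening with sodium benzyloxide (BnOH, NaH, THF, 0 °C → rt) gives benzyl 2,4-dihydroxy-5-methyl-6-(13-methyltetradecyl)benzoate F5, and hydrogenolysis (H2, Pd/C, EtOAc, rt) gives 12 under neutral conditions.

**Further compounds**
F1 | step 5 | 7-hydroxy-2,2,5,6-tetramethyl-4H-1,3-benzodioxin-4-one | Cc1c(C)c(O)cc2OC(C)(C)OC(=O)c12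
F2 | step 5 | 7-(methoxymethoxy)-2,2,5,6-tetramethyl-4H-1,3-benzodioxin-4-one | COCOc1cc2OC(C)(C)OC(=O)c2c(C)c1C
F3 | step 5 | 7-(methoxymethoxy)-2,2,6-trimethyl-5-(13-methyltetradecyl)-4H-1,3-benzodioxin-4-one | COCOc1cc2OC(C)(C)OC(=O)c2c(CCCCCCCCCCCCC(C)C)c1C
F4 | step 4 | 6-(4-hydroxy-3-methyl-2-oxopentyl)-2,2-dimethyl-4H-1,3-dioxin-4-one (diastereomer mixture) | CC(O)C(C)C(=O)CC1=CC(=O)OC(C)(C)O1
F5 | step 6 | benzyl 2,4-dihydroxy-5-methyl-6-(13-methyltetradecyl)benzoate | Cc1c(O)cc(O)c(C(=O)OCc2ccccc2)c1CCCCCCCCCCCCC(C)C
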